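**Plan**
1. Cuts: C7=C8 (olefination of a C8 lactol with a ring-A C7 sulfone), then C9=C10 (ring-closing metathesis of the methacrylate of a C11 vinyl carbinol), then C10–C11 (vinyl Grignard on a C11 aldehyde). Ring B goes back to a quinone monoketal of a terephthalate, ring A to epoxygeranyl acetate.
2. Enabling feature: in the Z-trisubstituted C9(Me)=C10 alkene, C8 and the carbinol carbon C11 lie on the same side, so O11–C11–C10=C9–C8(=O) can be held as a five-membered α-methylbutenolide with O11 as ring oxygen.
3. Forward: ring A closes by radical epoxy-polyene cyclization; ring B comes from dearomatisation, epoxidation and two ketone reductions; the temporary lactone ring closes by metathesis, is opened by half-reduction and joined to ring A by olefination; one desilylation ends the route.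
4. Stereochemistry: C2/C6 from Shi epoxidation and the chair cyclization; C12/C13 from tartrate-mediated epoxidation; C17 and C14 from hydride attack on the oxirane face; C11 from non-chelate (Felkin–Anh/Cornforth) vinyl addition; 9Z from the lactone ring, 7E from the Julia–Kocienski step.

Key step: step 20

Numbering: target locants are used. Ring A is C1 (CMe2), C2 (carbinol), C5 (methylidene carbon), C6; the chain is C7–C11; ring B is C12 (oxirane carbon bearing C11), C13 (oxirane CH), C14, C15 (bears C18H2O), C16, C17. In ring B the oxirane oxygen is on the β-face; C11, O14 and O17 are α. TBS = tert-butyldimethylsilyl, TES = triethylsilyl.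

Assumption: one enantiomer of diisopropyl tartrate steers the peroxide to the β-face in step 11; a calibration run settles which is used, with nothing else changed.

Step 1
Reactants: 1 geranyl acetate
Product: 2 (R)-6,7-epoxygeranyl acetate
Conditions: D-fructose-derived Shi ketone (0.3 equiv), KHSO5 (as 2KHSO5·KHSO4·K2SO4), K2CO3, Bu4NHSO4, MeCN/CH2(OMe)2/aq. Na2B4O7–Na2EDTA, 0 °C
Reagents that add atoms: potassium peroxymonosulfate, [K+].[O-]S(=O)(=O)OO
Why: Shi epoxidation: the dioxirane of the ketone oxidises only the electron-rich distal trisubstituted alkene (the allylic acetate alkene is deactivated) through the spiro transition state, which should give the (R)-epoxide whose CH becomes C2.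

Step 2
Reactants: 2 (R)-6,7-epoxygeranyl acetate
Product: 3 cis-hydroxy acetate [(1S,3R)-3-hydroxy-2,2-dimethyl-6-methylidenecyclohexyl]methyl acetate
Conditions: Cp2TiCl2 (2.2 equiv), Mn dust, THF, rt; then 1 M aq. HCl
Reagents that add atoms: none
Why: Titanocene-mediated radical epoxy-polyene cyclization: Cp2TiCl (trivalent titanium, formed from Cp2TiCl2 and Mn) opens the oxirane to the tertiary radical, which closes 6-endo through a chair with the titanoxy and acetoxymethyl groups equatorial (C6 cis to O2), and trapping by a second Cp2TiCl with β-hydride elimination leaves the exocyclic C5 methylidene.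

Step 3
Reactants: 3 cis-hydroxy acetate
Product: 4 TES ether of 3
Conditions: TESOTf (1.3 equiv), 2,6-lutidine, CH2Cl2, 0 °C
Reagents that add atoms: triethylsilyl trifluoromethanesulfonate, CC[Si](CC)(CC)OS(=O)(=O)C(F)(F)F
Why: Silyl ether formation with the triflate, needed for the neopentyl-type secondary alcohol; the triethylsilyl group is chosen because it leaves easily from this hindered position in the last step.

Step 4
Reactants: 4 TES ether acetate
Product: 5 ring-A primary alcohol [(1S,3R)-2,2-dimethyl-6-methylidene-3-(triethylsilyloxy)cyclohexyl]methanol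
Conditions: K2CO3 (0.2 equiv), MeOH, 0 °C to rt
Reagents that add atoms: none
Why: Base-catalysed transesterification of the primary acetate with methanol; the hindered silyl ether and the alkene are untouched.

Step 5
Reactants: 5 ring-A primary alcohol
Product: 6 phenyltetrazolyl sulfide of ring A
Conditions: 1-phenyl-1H-tetrazole-5-thiol, PPh3, DIAD, THF, 0 °C to rt
Reagents that add atoms: 1-phenyl-1H-tetrazole-5-thiol, Sc1nnnn1-c1ccccc1
Why: Mitsunobu thioetherification of the primary alcohol with the acidic tetrazole thiol; C6 is not involved and keeps its configuration.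

Step 6
Reactants: 6 phenyltetrazolyl sulfide
Product: 7 ring-A C7 phenyltetrazolyl sulfone
Conditions: (NH4)6Mo7O24·4H2O (0.1 equiv), 30% H2O2, EtOH, 0 °C to rt
Reagents that add atoms: hydrogen peroxide, OO
Why: Molybdate-catalysed peroxide oxidation of sulfide to sulfone; the peroxomolybdate attacks sulfur and leaves the 1,1-disubstituted alkene alone.

Step 7
Reactants: 8 diethyl 2,5-dihydroxyterephthalate
Product: 9 diethyl 2-hydroxy-5-methoxyterephthalate
Conditions: MeI (1.0 equiv), K2CO3 (1.0 equiv), DMF, rt
Reagents that add atoms: iodomethane, CI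
Why: Williamson O-methylation with one equivalent each of base and iodide, a statistical desymmetrisation from which the monoether is separated and unreacted 8 is recycled.

Step 8
Reactants: 9 diethyl 2-hydroxy-5-methoxyterephthalate
Product: 10 4-(ethoxycarbonyl)-5-hydroxy-2-methoxybenzoic acid
Conditions: LiOH·H2O (2.5 equiv), THF/H2O, rt; then 1 M HCl
Reagents that add atoms: lithium hydroxide, [Li+].[OH-]
Why: Chemoselective saponification: as the phenoxide, the ester ortho to O− is a vinylogous carboxylate and resists hydroxide, so only the ester ortho to OMe should be cleaved.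

Step 9
Reactants: 10 4-(ethoxycarbonyl)-5-hydroxy-2-methoxybenzoic acid
Product: 11 ethyl 2-hydroxy-4-(hydroxymethyl)-5-methoxybenzoate
Conditions: BH3·SMe2 (2.2 equiv), THF, 0 °C; MeOH quench
Reagents that add atoms: none
Why: Chemoselective borane reduction of the carboxylic acid through its acyloxyborane; at 0 °C the chelated aryl ester should be left.

Step 10
Reactants: 11 ethyl 2-hydroxy-4-(hydroxymethyl)-5-methoxybenzoate
Product: 12 quinone monoketal ethyl 4-(hydroxymethyl)-3,3-dimethoxy-6-oxocyclohexa-1,4-diene-1-carboxylate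
Conditions: PhI(OAc)2 (1.1 equiv), MeOH, 0 °C
Reagents that add atoms: methanol, CO
Why: Oxidative dearomatisation of a para-methoxyphenol by the hypervalent iodine reagent in methanol; methanol adds para to the phenol oxygen to give the quinone monoketal.

Step 11
Reactants: 12 quinone monoketal
Product: 13 12,13-epoxy ketone (oxirane oxygen β)
Conditions: Ph3COOH (2 equiv), NaN(SiMe3)2 (3 equiv), diisopropyl tartrate (1.2 equiv) of the handedness that gives the β-oxirane, 4 Å molecular sieves, toluene, −78 to −50 °C; aq. NH4Cl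
Reagents that add atoms: triphenylmethyl hydroperoxide, OOC(c1ccccc1)(c1ccccc1)c1ccccc1
Why: Tartrate-mediated nucleophilic (Weitz–Scheffer) epoxidation of a hydroxymethyl quinone monoketal: the sodium alkoxide of the C18 hydroxyl and the tartrate bind sodium trityl peroxide and deliver it to C13, the only unsubstituted β-carbon (β to both ketone and ester), and the enolate closes the oxirane, so the tartrate fixes C12 and C13.

Step 12
Reactants: 13 12,13-epoxy ketone
Product: 14 C17 alcohol (O17 α)
Conditions: NaBH4, CeCl3·7H2O, MeOH, −78 °C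
Reagents that add atoms: none
Why: Luche 1,2-reduction of the C17 enone carbonyl with the ester untouched; hydride is expected on the oxirane face, away from the ester on the quaternary C12 to which cerium is chelated, which puts O17 α and cis to the ester.

Step 13
Reactants: 14 C17 alcohol
Product: 15 hydroxy enone (C14 ketone)
Conditions: PPTS (cat.), acetone/H2O (10:1), rt
Reagents that add atoms: water, O
Why: Acid-catalysed hydrolysis of the allylic dimethyl ketal to the enone; the electron-poor oxirane between ester and ketone should resist opening under these mild conditions.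

Step 14
Reactants: 15 hydroxy enone
Product: 16 bis-TBS enone
Conditions: TBSOTf (2.5 equiv), 2,6-lutidine, CH2Cl2, −78 °C
Reagents that add atoms: tert-butyldimethylsilyl trifluoromethanesulfonate, CC(C)(C)[Si](C)(C)OS(=O)(=O)C(F)(F)F
Why: Silyl ether formation at the primary and the hindered secondary hydroxyl with the triflate at low temperature, where 2,6-lutidine does not enolise the enone.

Step 15
Reactants: 16 bis-TBS enone
Product: 17 C14 alcohol (O14 α)
Conditions: NaBH4, CeCl3·7H2O, MeOH, −78 °C
Reagents that add atoms: none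
Why: Luche 1,2-reduction of the C14 enone carbonyl; the α-face is screened by the C17 silyl ether and the C12 ester, so hydride should arrive on the oxirane face and leave O14 α, anti to the oxirane.

Step 16
Reactants: 17 C14 alcohol
Product: 18 tris-TBS ester
Conditions: TBSOTf (1.3 equiv), 2,6-lutidine, CH2Cl2, −78 to 0 °C
Reagents that add atoms: tert-butyldimethylsilyl trifluoromethanesulfonate, CC(C)(C)[Si](C)(C)OS(=O)(=O)C(F)(F)F
Why: Silyl ether formation at the secondary allylic alcohol; no stereocenter is touched.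

Step 17
Reactants: 18 tris-TBS ester
Product: 19 C11 aldehyde
Conditions: i-Bu2AlH (1.2 equiv), toluene, −78 °C; aq. KNaC4H4O6
Reagents that add atoms: none
Why: Partial reduction of the ester: the aluminium hemiacetal of this neopentyl α-oxygenated ester is stable at −78 °C and gives the aldehyde on work-up, and C12 carries no hydrogen and cannot epimerise.

Step 18
Reactants: 19 C11 aldehyde; 20 vinylmagnesium bromide
Product: 21 (11S)-vinyl carbinol
Conditions: THF, −78 °C; aq. NH4Cl
Reagents that add atoms: vinylmagnesium bromide (compound 20), C=C[Mg]Br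
Why: Grignard addition to an α,β-epoxy aldehyde under Felkin–Anh/Cornforth (non-chelate) control: with the carbonyl turned away from the oxirane C–O bond, vinyl should add on the open outer face beside the oxirane oxygen and not under the ring where the silyl ethers sit, giving the anti (11S) carbinol.

Step 19
Reactants: 21 (11S)-vinyl carbinol; 22 methacryloyl chloride
Product: 23 methacrylate of the C11 vinyl carbinol
Conditions: i-Pr2NEt, DMAP (0.2 equiv), CH2Cl2, 0 °C to rt
Reagents that add atoms: methacryloyl chloride (compound 22), CC(=C)C(Cl)=O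
Why: DMAP-catalysed acylation of the hindered secondary allylic alcohol by the acid chloride; no stereocenter is touched.

Step 20
Reactants: 23 methacrylate of the C11 vinyl carbinol
Product: 24 α-methylbutenolide
Conditions: second-generation Grubbs catalyst (H2IMes)(PCy3)Cl2Ru=CHPh (10 mol %), toluene (5 mM), 80 °C
Reagents that add atoms: none
Why: Ring-closing metathesis of an allylic methacrylate, a known way to α-methylbutenolides: the ruthenium benzylidene exchanges onto the monosubstituted vinyl group, the resulting C10 alkylidene adds [2+2] to the methacrylate C9=CH2, and cycloreversion releases ethene. The ring O11–C11–C10=C9–C8(=O) closes as a five-membered lactone with the new C9=C10 bond endocyclic, so C8 and C11 can only be cis, which is the 9Z geometry of the target. No stereocenter is formed; C11 comes from step 18 and is not touched. The step needs the two terminal alkenes to react in preference to the ring-B C15=C16 bond, which is trisubstituted and flanked by silyloxy groups and should not load the catalyst. It also needs ring closure to win over cross-metathesis dimerisation, which high dilution and the ease of five-membered closure secure. The N-heterocyclic carbene catalyst is chosen because the 1,1-disubstituted, electron-poor methacrylate alkene is sluggish with first-generation catalysts; the oxirane and silyl ethers are spectators.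

Step 21
Reactants: 24 α-methylbutenolide
Product: 25 lactol (C8 anomers)
Conditions: i-Bu2AlH (1.1 equiv), CH2Cl2, −78 °C; aq. KNaC4H4O6; crude lactol used at once
Reagents that add atoms: none
Why: Half-reduction of the lactone carbonyl to the lactol at −78 °C; the lactol is kept neutral and unpurified because acid would dehydrate it to a furan.

Step 22
Reactants: 25 lactol; 7 ring-A C7 phenyltetrazolyl sulfone
Product: 27 silyl-protected (7E,9Z,11S)-dienol (O2 TES; O14/O17/O18 TBS), via open Z-hydroxy enal 26 (not isolated)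
Conditions: KN(SiMe3)2 (2.8 equiv) added to 25 and 7 (1.5 equiv), THF, −78 °C to rt; aq. NH4Cl
Reagents that add atoms: none
Why: Julia–Kocienski olefination: base opens the lactol to the potassium alkoxide of hydroxy enal 26, the metallated sulfone adds to C8, and Smiles rearrangement with loss of SO2 and the tetrazolone should give the (7E)-alkene, while the C11 alkoxide prevents γ-deprotonation so that the 9Z geometry and C11 are kept.

Step 23
Reactants: 27 silyl-protected dienol
Product: 28 target CNP0357844.1
Conditions: Bu4NF/AcOH (1:1, excess), THF, 0 °C to rt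
Reagents that add atoms: none
Why: Fluoride-mediated cleavage of all four silyl ethers, buffered with acetic acid so that the epoxy alcohols do not undergo base-induced epoxide migration.

**Compound list**
1 | geranyl acetate, (2E)-3,7-dimethylocta-2,6-dien-1-yl acetate | CC(C)=CCC/C(C)=C/COC(C)=O | starting material
2 | (R)-6,7-epoxygeranyl acetate, (2E)-5-[(2R)-3,3-dimethyloxiran-2-yl]-3-methylpent-2-en-1-yl acetate | CC(=O)OC/C=C(\C)CC[C@H]1OC1(C)C | intermediate
3 | [(1S,3R)-3-hydroxy-2,2-dimethyl-6-methylidenecyclohexyl]methyl acetate (OH and CH2OAc cis) | C=C1CC[C@@H](O)C(C)(C)[C@H]1COC(C)=O | intermediate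
4 | [(1S,3R)-2,2-dimethyl-6-methylidene-3-(triethylsilyloxy)cyclohexyl]methyl acetate | C=C1CC[C@@H](O[Si](CC)(CC)CC)C(C)(C)[C@H]1COC(C)=O | intermediate
5 | [(1S,3R)-2,2-dimethyl-6-methylidene-3-(triethylsilyloxy)cyclohexyl]methanol | C=C1CC[C@@H](O[Si](CC)(CC)CC)C(C)(C)[C@H]1CO | intermediate
6 | 5-({[(1S,3R)-2,2-dimethyl-6-methylidene-3-(triethylsilyloxy)cyclohexyl]methyl}sulfanyl)-1-phenyl-1H-tetrazole | C=C1CC[C@@H](O[Si](CC)(CC)CC)C(C)(C)[C@H]1CSc1nnnn1-c1ccccc1 | intermediate
7 | 5-({[(1S,3R)-2,2-dimethyl-6-methylidene-3-(triethylsilyloxy)cyclohexyl]methyl}sulfonyl)-1-phenyl-1H-tetrazole (ring-A C7 sulfone) | C=C1CC[C@@H](O[Si](CC)(CC)CC)C(C)(C)[C@H]1CS(=O)(=O)c1nnnn1-c1ccccc1 | intermediate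
8 | diethyl 2,5-dihydroxyterephthalate | CCOC(=O)c1cc(O)c(cc1O)C(=O)OCC | starting material
9 | diethyl 2-hydroxy-5-methoxyterephthalate | CCOC(=O)c1cc(OC)c(cc1O)C(=O)OCC | intermediate
10 | 4-(ethoxycarbonyl)-5-hydroxy-2-methoxybenzoic acid | CCOC(=O)c1cc(OC)c(cc1O)C(=O)O | intermediate
11 | ethyl 2-hydroxy-4-(hydroxymethyl)-5-methoxybenzoate | CCOC(=O)c1cc(OC)c(CO)cc1O | intermediate
12 | ethyl 4-(hydroxymethyl)-3,3-dimethoxy-6-oxocyclohexa-1,4-diene-1-carboxylate (quinone monoketal) | CCOC(=O)C1=CC(OC)(OC)C(CO)=CC1=O | intermediate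
13 | ethyl (1S,6R)-4-(hydroxymethyl)-5,5-dimethoxy-2-oxo-7-oxabicyclo[4.1.0]hept-3-ene-1-carboxylate (12,13-oxirane, oxygen β) | CCOC(=O)[C@]12O[C@H]1C(OC)(OC)C(CO)=CC2=O | intermediate
14 | ethyl (1R,2S,6R)-2-hydroxy-4-(hydroxymethyl)-5,5-dimethoxy-7-oxabicyclo[4.1.0]hept-3-ene-1-carboxylate (O17 α, cis to the ester) | CCOC(=O)[C@]12O[C@H]1C(OC)(OC)C(CO)=C[C@@H]2O | intermediate
15 | ethyl (1R,2S,6R)-2-hydroxy-4-(hydroxymethyl)-5-oxo-7-oxabicyclo[4.1.0]hept-3-ene-1-carboxylate | CCOC(=O)[C@]12O[C@H]1C(=O)C(CO)=C[C@@H]2O | intermediate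
16 | ethyl (1S,2S,6R)-2-(TBS-oxy)-4-(TBS-oxymethyl)-5-oxo-7-oxabicyclo[4.1.0]hept-3-ene-1-carboxylate | CCOC(=O)[C@]12O[C@H]1C(=O)C(CO[Si](C)(C)C(C)(C)C)=C[C@@H]2O[Si](C)(C)C(C)(C)C | intermediate
17 | ethyl (1S,2S,5R,6S)-5-hydroxy-2-(TBS-oxy)-4-(TBS-oxymethyl)-7-oxabicyclo[4.1.0]hept-3-ene-1-carboxylate (O14 α, anti to the oxirane) | CCOC(=O)[C@]12O[C@H]1[C@H](O)C(CO[Si](C)(C)C(C)(C)C)=C[C@@H]2O[Si](C)(C)C(C)(C)C | intermediate
18 | ethyl (1S,2S,5R,6S)-2,5-bis(TBS-oxy)-4-(TBS-oxymethyl)-7-oxabicyclo[4.1.0]hept-3-ene-1-carboxylate | CCOC(=O)[C@]12O[C@H]1[C@H](O[Si](C)(C)C(C)(C)C)C(CO[Si](C)(C)C(C)(C)C)=C[C@@H]2O[Si](C)(C)C(C)(C)C | intermediate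
19 | (1S,2S,5R,6S)-2,5-bis(TBS-oxy)-4-(TBS-oxymethyl)-7-oxabicyclo[4.1.0]hept-3-ene-1-carbaldehyde | O=C[C@]12O[C@H]1[C@H](O[Si](C)(C)C(C)(C)C)C(CO[Si](C)(C)C(C)(C)C)=C[C@@H]2O[Si](C)(C)C(C)(C)C | intermediate
20 | vinylmagnesium bromide | C=C[Mg]Br | starting material
21 | (1S)-1-[(1S,2S,5R,6S)-2,5-bis(TBS-oxy)-4-(TBS-oxymethyl)-7-oxabicyclo[4.1.0]hept-3-en-1-yl]prop-2-en-1-ol (11S) | C=C[C@H](O)[C@]12O[C@H]1[C@H](O[Si](C)(C)C(C)(C)C)C(CO[Si](C)(C)C(C)(C)C)=C[C@@H]2O[Si](C)(C)C(C)(C)C | intermediate
22 | methacryloyl chloride | CC(=C)C(Cl)=O | starting material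
23 | (1S)-1-[(1S,2S,5R,6S)-2,5-bis(TBS-oxy)-4-(TBS-oxymethyl)-7-oxabicyclo[4.1.0]hept-3-en-1-yl]prop-2-en-1-yl 2-methylprop-2-enoate | C=C[C@H](OC(=O)C(C)=C)[C@]12O[C@H]1[C@H](O[Si](C)(C)C(C)(C)C)C(CO[Si](C)(C)C(C)(C)C)=C[C@@H]2O[Si](C)(C)C(C)(C)C | intermediate
24 | (5S)-5-[(1S,2S,5R,6S)-2,5-bis(TBS-oxy)-4-(TBS-oxymethyl)-7-oxabicyclo[4.1.0]hept-3-en-1-yl]-3-methylfuran-2(5H)-one | CC1=C[C@H](OC1=O)[C@]23O[C@H]2[C@H](O[Si](C)(C)C(C)(C)C)C(CO[Si](C)(C)C(C)(C)C)=C[C@@H]3O[Si](C)(C)C(C)(C)C | intermediate
25 | (5S)-5-[same ring-B unit]-3-methyl-2,5-dihydrofuran-2-ol (lactol, both C8 anomers) | CC1=C[C@H](OC1O)[C@]23O[C@H]2[C@H](O[Si](C)(C)C(C)(C)C)C(CO[Si](C)(C)C(C)(C)C)=C[C@@H]3O[Si](C)(C)C(C)(C)C | intermediate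
26 | (2Z,4S)-4-hydroxy-4-[same ring-B unit]-2-methylbut-2-enal (open form of 25, present as potassium alkoxide) | O=C/C(C)=C\[C@H](O)[C@]12O[C@H]1[C@H](O[Si](C)(C)C(C)(C)C)C(CO[Si](C)(C)C(C)(C)C)=C[C@@H]2O[Si](C)(C)C(C)(C)C | intermediate
27 | (7E,9Z,11S)-dienol: the target with O2 as TES ether and O14, O17 and O18 as TBS ethers | C=C1CC[C@@H](O[Si](CC)(CC)CC)C(C)(C)[C@H]1/C=C/C(C)=C\[C@H](O)[C@]12O[C@H]1[C@H](O[Si](C)(C)C(C)(C)C)C(CO[Si](C)(C)C(C)(C)C)=C[C@@H]2O[Si](C)(C)C(C)(C)C | intermediate
28 | CNP0357844.1, (1R,2S,5R,6S)-4-(hydroxymethyl)-1-{(1S,2Z,4E)-1-hydroxy-5-[(1S,3R)-3-hydroxy-2,2-dimethyl-6-methylidenecyclohexyl]-3-methylpenta-2,4-dien-1-yl}-7-oxabicyclo[4.1.0]hept-3-ene-2,5-diol; the C12 descriptor changes from S to R on desilylation with no change in space | C=C1CC[C@@H](O)C(C)(C)[C@H]1/C=C/C(C)=C\[C@H](O)[C@]12O[C@H]1[C@H](O)C(CO)=C[C@@H]2O | target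

**Step count**
Total: 23 steps. Longest linear sequence: 17 steps (8 to 28, steps 7–23); the ring-A sulfone 7 takes 6 steps.

**Steps most likely to fail**

Step 11. The tartrate complex may select the enantiofaces poorly, or the stabilised β-keto ester enolate may close the oxirane slowly and let the peroxide addition reverse. The fallback replaces reagent control by an auxiliary. Starting from 12, the dimethyl ketal is exchanged with (2S,4S)-pentane-2,4-diol (PPTS, benzene, removal of methanol) to give the chiral dioxane ketal F1. Weitz–Scheffer epoxidation with t-BuOOH/DBU, in which the ketal methyl groups shield one face of C13, gives the epoxy ketone F2. Luche reduction as in step 12 gives the C17 alcohol F3, and the hydrolysis of step 13 removes the auxiliary and returns to the route at 15. The antipode of the diol is chosen by the same test as the tartrate.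

Step 15. Hydride may attack anti to the oxirane, the usual preference of epoxy ketones, if the α-face groups shield too little. The fallback corrects the centre by inversion. Starting from 16, the reduction then gives the 14-epimeric alcohol F4; Mitsunobu esterification with 4-nitrobenzoic acid (PPh3, DIAD, THF) inverts C14 to give the 4-nitrobenzoate F5; methanolysis (K2CO3, MeOH, 0 °C) returns to the route at 17.

Step 18. Diastereoselectivity may be low or reversed if magnesium chelates the oxirane oxygen or the crowded aldehyde reacts from another rotamer. The fallback sets C11 by a catalyst. Starting from 19, the addition is run without regard to selectivity; the carbinol mixture containing the 11-epimer F6 is oxidised with Dess–Martin periodinane to the vinyl ketone F7; CBS reduction ((R)-2-methyl-CBS-oxazaborolidine, BH3·SMe2, −40 °C; the antipode if the vinyl group rather than C12 acts as the larger substituent) returns to the route at 21.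

**Further compounds**
F1 | step 11 | ethyl 4-(hydroxymethyl)-6-oxocyclohexa-1,4-diene-1-carboxylate 3-spiro ketal with (2S,4S)-pentane-2,4-diol (4,6-dimethyl-1,3-dioxane) | CCOC(=O)C1=CC2(O[C@@H](C)C[C@H](C)O2)C(CO)=CC1=O
F2 | step 11 | 12,13-epoxide of F1 (oxirane oxygen β) | CCOC(=O)[C@]12O[C@H]1C3(O[C@@H](C)C[C@H](C)O3)C(CO)=CC2=O
F3 | step 11 | C17 alcohol of F2 (O17 α) | CCOC(=O)[C@]12O[C@H]1C3(O[C@@H](C)C[C@H](C)O3)C(CO)=C[C@@H]2O
F4 | step 15 | 14-epimer of 17 (O14 β, syn to the oxirane) | CCOC(=O)[C@]12O[C@H]1[C@@H](O)C(CO[Si](C)(C)C(C)(C)C)=C[C@@H]2O[Si](C)(C)C(C)(C)C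
F5 | step 15 | 4-nitrobenzoate of 17 (O14 α) | CCOC(=O)[C@]12O[C@H]1[C@H](OC(=O)c3ccc(cc3)[N+](=O)[O-])C(CO[Si](C)(C)C(C)(C)C)=C[C@@H]2O[Si](C)(C)C(C)(C)C
F6 | step 18 | 11-epimer of 21, (11R)-vinyl carbinol | C=C[C@@H](O)[C@]12O[C@H]1[C@H](O[Si](C)(C)C(C)(C)C)C(CO[Si](C)(C)C(C)(C)C)=C[C@@H]2O[Si](C)(C)C(C)(C)C
F7 | step 18 | C11 vinyl ketone, 1-[ring-B unit of 19]prop-2-en-1-one | C=CC(=O)[C@]12O[C@H]1[C@H](O[Si](C)(C)C(C)(C)C)C(CO[Si](C)(C)C(C)(C)C)=C[C@@H]2O[Si](C)(C)C(C)(C)C
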